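## The problem

Target 32 is a C25 diacid (carbons numbered along its SMILES string) in which a cyclopentene and a cyclohexadiene share the C9–C24 bond, C9 being the inner end of both the C8=C9 alkene and the C10=C12 alkene that carries the C11 carboxyl group. A 7-oxabicyclo[2.2.1]heptane hangs from C12 through the C13 methylene, and C5 carries the CH(CH3)CH2CO2H chain (C1–C4). Four of the six stereocentres are contiguous (C2, C5, C24, C23): C5 and C24 are adjacent quaternary carbons with trans methyl groups, and C23 bears a free hydroxyl next to C24. C14 and C17 are remote from these and need their own source of chirality, although C14 follows from C17 through the oxygen bridge. C2 can control C5 only when both sit in a ring, C5 controls C24 poorly because each face of C24 meets one of the two C5 substituents, and C24, flanked by a quaternary alkyl and an alkenyl group, gives no dependable Felkin bias for C23. Three elements are fragile: the dienoic acid and its β,γ-unsaturated carbonyl precursors (double-bond migration), the C23 oxygen, which is β to a ketone in every open-chain precursor (retro-aldol, elimination), and the ether bridge, which opens when a C12 ketone is enolised toward C13 or when C14 is ionised by strong acid. The feature that invites the key step is the C8=C9 alkene standing directly on quaternary C24 inside the five-membered ring, with C24 bearing the oxygenated carbon C23. This is the pattern left when the α-carbon of an aldehyde enol ether (C23=C24) adds across a C8≡C9 alkyne held by the C5–C7 tether.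

## Retrosynthesis

**32 back to 29.** No skeletal bond is cut. The C11 acid is taken back to the aldehyde, the C23 hydroxyl to its silyl ether and the C4 acid to its methyl ester. Dienal 29 is chosen because it is the direct product of an aldol condensation, and the three late steps (30, 31, 32) are functional-group operations on a finished skeleton.

**C10=C12 (29 from 28).** This is the only bond of the six-membered ring that is an aldol retron. Cutting C9–C10 or C12–C22 instead would call for couplings at a tetrasubstituted diene. The cut removes the ring and leaves keto aldehyde 28, a cyclopentene with two arms. The forward step must enolise the C11 aldehyde (as its enamine) in preference to the C12 ketone, and must leave C8=C9 and the C23 silyloxy group in place.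

**C22–C23 (25 from 16 and 24).** This bond separates the remote C14/C17 pair from the four contiguous centres and divides the skeleton into a C11 methyl ketone 24 and an aldehyde 16 with fourteen skeletal carbons. A cut at C12–C13 would instead need a carbanion β to the bridge oxygen, which would eliminate. The forward aldol must enolise 24 at its methyl group and set C23 by reagent control.

**C9–C24 (16 from 15), the key cut.** Opening the cyclopentene here turns the C8=C9 alkene into an alkyne and C24 into the α-carbon of an aldehyde enol ether. Cutting C5–C24 or C5–C7 would require forming a quaternary carbon by an intermolecular reaction next to another quaternary carbon. Precursor 15 is acyclic and has only C2 and C5 as stereocentres. The forward reaction must be 5-endo selective and must discriminate the faces of C24.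

**15 back to lactone 9.** The enol ether comes from aldehyde 14, which is the one-carbon homologue of methyl ketone 12. Ketone 12 and its ester come from lactone 9 by addition of a methyl nucleophile to the lactone carbonyl (C24) and oxidation of the released C4 alcohol (10, 11). The lactone is kept up to this point because it is what fixes C5 relative to C2.

**9 back to 5 and 1.** The two α-substituents of the lactone are cut in the order propargyl, then methyl, giving 8, then 7 and bromide 4. The second alkylation enters anti to the ring methyl, so the order methyl first, propargyl second gives the required C5 configuration. Lactone 7 comes from half-ester 5 by reduction of the acid arm (via 6), and bromide 4 from butynol 1 via 2 and 3.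

**24 back to 17 and 18.** The oxygen bridge and the C18–C21 bond are cut together, giving epoxy diene 21. One catalytic epoxidation then sets C17, and the cyclisation relays it to C14. Diene 20 (from 19) is the allylation product of homoallylic alcohol 17 with bromide 18. The carbinol carbon of 17 becomes the C12 ketone after the cyclisation (22, 23).

## Roads not taken

Alternative 1: The cut lies inside the oxabicycle of the ketone fragment. O–C14, C14–C15 and C16–C17 are disconnected, leading to diazo keto ester aldehyde A2 and phenyl vinyl sulfone A3. In the forward sense Rh2(OAc)4 generates a carbenoid at C14 of A2, the C17 aldehyde oxygen closes a five-membered carbonyl ylide, and the dipole adds to A3 to give bicyclic keto ester A1.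
- Merits: the bridge is formed with unambiguous connectivity in one step, with no competing proton loss, and the regiochemistry of the cycloaddition is predictable.
- Weak points: A1 is racemic unless the chiral ligands of a catalyst such as Rh2(DOSP)4 (of the appropriate hand) stay associated with the ylide during the cycloaddition, which is not dependable. A1 also carries three groups the target does not need. The C21 ketone lies between two fully substituted carbons and must be deoxygenated, and it makes A1 a non-enolisable β-keto ester open to retro-Claisen cleavage. The sulfone must be removed. The bridgehead ester must still be extended by two carbons to the methyl ketone.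
- Comparison: this road is safer for the ring-forming event itself. The chosen plan sets against it a six-step route to 24 in which a catalytic epoxidation supplies the absolute configuration and nothing has to be removed afterwards. Alternative 1 also leaves the hydrindane problem untouched.

Alternative 2: C9–C24 and C22–C23 are cut together. The precursor A5 carries a dienyl ester (C9=C10–C12=C22, activated by a C8 ketone) and the same kind of silyl enol ether (C24=C23) on one chain. On heating or with a Lewis acid the electron-poor diene adds to the enol ether with inverse electron demand and gives hydrindanone A4.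
- Merits: two bonds, both carbocycles and the centres C24 and C23 arise in one step; the oxabicycle is already attached; C11 is already an ester. After the key step this road is shorter than the chosen one.
- Weak points: the dienophile is a trisubstituted enol ether that must form a quaternary carbon next to quaternary C5, so the C5-to-C24 facial problem is the same as in the chosen plan, and here no chiral catalyst is at hand. The 4-oxo-dienoate unit of A5 is a strong Michael acceptor and makes A5 fragile. A4 has a C8 ketone and a C9 hydrogen, so the C8=C9 alkene must still be made in two further operations (O-triflation of the C8 enolate, then hydride reduction of the C–O bond).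
- Comparison: the chosen plan forms fewer bonds in its key step but places C8=C9 directly, can bring a ligand to bear on C24, and sets C23 separately with a chiral boron reagent.

Alternative 3: The oxabicycle is cut last, at C18–C21 and O–C14. The precursor A7 is the complete dienoate carrying a 2-substituted hepta-1,5-diene epoxide in place of the bicycle. A Lewis acid opens the epoxide at C18, the C14=C21 alkene attacks, and the epoxide oxygen captures the C14 cation to give A6, the silylated dimethyl ester of the target.
- Merits: this is the most convergent road and probably about two steps shorter, since the side-chain ketone needs no protecting-group steps. It also avoids carrying a ketone β to the bridge oxygen through enolisation.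
- Weak points: the C14 cation is formed next to C13, whose hydrogens are allylic to the dienoate, so proton loss to a conjugated triene competes directly with oxygen capture. The Lewis acid meets the whole acid-sensitive diene and the C23 silyl ether at the penultimate stage. The epoxide of A7 must either survive the end-game or be introduced late among four alkenes.
- Comparison: the chosen plan runs the same cationic event early, on a small C11 substrate with nothing else to ionise, where a poor outcome costs little. It pays for this with two protecting-group steps and with the care needed in enolising 24.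

Key step: step 12

Assumptions:
- Half-ester 5 is taken as the commercial (R)-compound (also the product of desymmetrising 3-methylglutaric anhydride or its dimethyl ester).
- Alcohol 17 is used as the racemate because its carbinol carbon becomes a ketone.
- The ligand in step 12 is whichever antipode proves matched.

## Steps

Step 1
Reactants: 1 but-3-yn-1-ol
Product: 2 tert-butyl(but-3-yn-1-yloxy)dimethylsilane
Conditions: TBSCl, imidazole, CH2Cl2, 0 °C → rt
Reagents that add atoms: tert-butyldimethylsilyl chloride, CC(C)(C)[Si](C)(C)Cl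
Why: Imidazole-promoted silylation of a primary alcohol; the terminal alkyne is inert.

Step 2
Reactants: 2 tert-butyl(but-3-yn-1-yloxy)dimethylsilane
Product: 3 5-{[tert-butyl(dimethyl)silyl]oxy}pent-2-yn-1-ol
Conditions: n-BuLi, THF, −78 °C; (CH2O)n, −78 °C → rt
Reagents that add atoms: paraformaldehyde (as formaldehyde), C=O
Why: Hydroxymethylation of a lithium acetylide; the silyl ether tolerates the base.

Step 3
Reactants: 3 5-{[tert-butyl(dimethyl)silyl]oxy}pent-2-yn-1-ol
Product: 4 [(5-bromopent-3-yn-1-yl)oxy](tert-butyl)dimethylsilane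
Conditions: CBr4, PPh3, CH2Cl2, 0 °C
Reagents that add atoms: carbon tetrabromide, BrC(Br)(Br)Br
Why: Appel bromination of a primary propargylic alcohol under neutral conditions that spare the silyl ether.

Step 4
Reactants: 5 (3R)-5-methoxy-3-methyl-5-oxopentanoic acid
Product: 7 (4R)-4-methyloxan-2-one, via methyl (3R)-5-hydroxy-3-methylpentanoate 6 (not isolated)
Conditions: BH3·SMe2, THF, 0 °C → rt; MeOH; TsOH·H2O (cat.), PhMe, rt
Reagents that add atoms: none
Why: Borane reduces the carboxylic acid in the presence of the ester, and the hydroxy ester lactonises under acid. The stereocentre (future C2) is not touched and keeps the R descriptor.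

Step 5
Reactants: 7 (4R)-4-methyloxan-2-one
Product: 8 (3S,4R)-3,4-dimethyloxan-2-one
Conditions: LiN(i-Pr)2, THF, −78 °C; MeI, −78 → −40 °C
Reagents that add atoms: iodomethane, CI
Why: Lactone enolate methylation, expected trans to the ring methyl. The configuration of this carbon is erased in step 6, so any cis isomer is carried along.

Step 6
Reactants: 8 (3S,4R)-3,4-dimethyloxan-2-one; 4 [(5-bromopent-3-yn-1-yl)oxy](tert-butyl)dimethylsilane
Product: 9 (3S,4R)-3-(5-{[tert-butyl(dimethyl)silyl]oxy}pent-2-yn-1-yl)-3,4-dimethyloxan-2-one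
Conditions: LiN(i-Pr)2, THF, −78 °C; DMPU, 4, −78 → −30 °C
Reagents that add atoms: none
Why: Alkylation of the α-methyl lactone enolate with a reactive propargylic bromide. The ring methyl on C2 turns pseudo-axial to avoid the enolate methyl and shields one face, so the propargyl group should enter anti to it and set quaternary C5 as S.

Step 7
Reactants: 9 (3S,4R)-3-(5-{[tert-butyl(dimethyl)silyl]oxy}pent-2-yn-1-yl)-3,4-dimethyloxan-2-one
Product: 10 (3S)-8-{[tert-butyl(dimethyl)silyl]oxy}-3-[(2R)-4-hydroxybutan-2-yl]-3-methyloct-5-yn-2-one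
Conditions: MeLi (1.1 equiv), THF, −78 °C; aq. NH4Cl
Reagents that add atoms: methyllithium, [Li]C
Why: Single addition of an organolithium to a lactone. The hindered lithium hemiketalate persists until the quench, so the hydroxy methyl ketone (in equilibrium with its lactol) should result without a second addition.

Step 8
Reactants: 10 (3S)-8-{[tert-butyl(dimethyl)silyl]oxy}-3-[(2R)-4-hydroxybutan-2-yl]-3-methyloct-5-yn-2-one
Product: 11 (3R,4S)-4-acetyl-9-{[tert-butyl(dimethyl)silyl]oxy}-3,4-dimethylnon-6-ynoic acid
Conditions: TEMPO (cat.), PhI(OAc)2, MeCN/H2O, rt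
Reagents that add atoms: water, O
Why: Oxoammonium oxidation of the primary alcohol through the aldehyde hydrate to the acid. The ketone, alkyne and silyl ether are inert, and the lactol is drained through its open form.

Step 9
Reactants: 11 (3R,4S)-4-acetyl-9-{[tert-butyl(dimethyl)silyl]oxy}-3,4-dimethylnon-6-ynoic acid
Product: 12 methyl (3R,4S)-4-acetyl-9-{[tert-butyl(dimethyl)silyl]oxy}-3,4-dimethylnon-6-ynoate
Conditions: MeI, K2CO3, DMF, rt
Reagents that add atoms: iodomethane, CI
Why: O-Alkylation of the carboxylate; the hindered methyl ketone is not C-alkylated by carbonate.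

Step 10
Reactants: 12 methyl (3R,4S)-4-acetyl-9-{[tert-butyl(dimethyl)silyl]oxy}-3,4-dimethylnon-6-ynoate
Product: 14 methyl (3R,4S)-9-{[tert-butyl(dimethyl)silyl]oxy}-3,4-dimethyl-4-(1-oxopropan-2-yl)non-6-ynoate, via methyl enol ether 13 (not isolated)
Conditions: Ph3P(CH2OMe)Cl, KN(SiMe3)2, THF, 0 → 40 °C; then 2 M aq. HCl, THF, 0 °C
Reagents that add atoms: (methoxymethyl)triphenylphosphonium chloride, COC[P+](c1ccccc1)(c1ccccc1)c1ccccc1.[Cl-]; water, O
Why: Wittig methoxymethylenation of the ketone (the non-stabilised ylide does not attack the ester), then hydrolysis of the β,β-disubstituted enol ether to the homologous aldehyde. The new α-carbon (C24) is formed as both epimers, which is irrelevant because it becomes sp2 in step 11; any loss of the primary silyl ether in the acid is repaired there as well.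

Step 11
Reactants: 14 methyl (3R,4S)-9-{[tert-butyl(dimethyl)silyl]oxy}-3,4-dimethyl-4-(1-oxopropan-2-yl)non-6-ynoate
Product: 15 methyl (3R,4S)-9-{[tert-butyl(dimethyl)silyl]oxy}-4-[(1E)-1-{[tert-butyl(dimethyl)silyl]oxy}prop-1-en-2-yl]-3,4-dimethylnon-6-ynoate
Conditions: TBSOTf (excess), Et3N, CH2Cl2, 0 °C → rt
Reagents that add atoms: tert-butyldimethylsilyl triflate, CC(C)(C)[Si](C)(C)OS(=O)(=O)C(F)(F)F
Why: Soft enolisation of the aldehyde (O-silylation, then deprotonation at C24). The E isomer is expected because the silyloxy group avoids the quaternary C5, and the ester enolises far more slowly under these conditions.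

Step 12
Reactants: 15 methyl (3R,4S)-9-{[tert-butyl(dimethyl)silyl]oxy}-4-[(1E)-1-{[tert-butyl(dimethyl)silyl]oxy}prop-1-en-2-yl]-3,4-dimethylnon-6-ynoate
Product: 16 methyl (3R)-3-[(1S,2R)-3-(2-{[tert-butyl(dimethyl)silyl]oxy}ethyl)-2-formyl-1,2-dimethylcyclopent-3-en-1-yl]butanoate
Conditions: DTBM-SEGPHOS(AuCl)2 (5 mol %, the enantiomer that gives 16), AgNTf2 (10 mol %), CH2Cl2/MeOH 10:1, 0 °C → rt
Reagents that add atoms: none
Why: The cationic monovalent gold centre binds the C8≡C9 alkyne and the enol ether carbon C24 attacks C9 anti to gold, giving a C8 vinyl-gold species and a silyloxocarbenium ion at C23; methanol takes the silyl group and protonates the C8–Au bond, releasing aldehyde 16 and the catalyst. The closest known reaction type is the gold-catalysed 5-endo-dig carbocyclisation of silyl enol ethers onto alkynes (Conia-ene type), which accepts internal alkynes and fully substituted nucleophilic carbons and has enantioselective versions with bis(phosphine)digold complexes. The cyclopentene (C24, C5, C7, C8, C9) closes in the 5-endo-dig mode; attack at C8 would be a strained 4-exo closure, so the C8=C9 alkene and the C10 arm arise in their final positions. The only new stereocentre is C24, and it is controlled by the chiral ligand on gold, which differentiates the two faces of the enol ether as it meets the bound alkyne. The substrate's own bias is small: in either reacting rotamer one C5 substituent eclipses the C25 methyl and the other the C23 methine, and since C23–H is no larger than a methyl group the C2 chain has no clear reason to avoid it. The step therefore needs regioselectivity for C9, chemoselectivity for C-attack over hydrolysis or oxygen attack, and facial selectivity that places C23 anti to the C2 chain and cis to the C6 methyl. The three-atom tether and the quaternary C5 secure the first, the poorly nucleophilic silyl ether and ester oxygens and the single E geometry the second, and the ligand the third.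

Step 13
Reactants: 17 4-methylpent-4-en-2-ol; 18 1-bromo-3-methylbut-2-ene
Product: 19 8-methyl-4-methylidenenon-7-en-2-ol
Conditions: n-BuLi (2.2 equiv), TMEDA, Et2O/hexane, 0 °C → rt; then 18, −78 → 0 °C
Reagents that add atoms: none
Why: Alkoxide-directed lithiation of the allylic methyl group gives a dianion whose symmetrical allyl terminus is alkylated by the primary allylic bromide, as known for 3-methylbut-3-en-1-ol. The carbinol configuration is irrelevant.

Step 14
Reactants: 19 8-methyl-4-methylidenenon-7-en-2-ol
Product: 20 tert-butyldimethyl[(8-methyl-4-methylidenenon-7-en-2-yl)oxy]silane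
Conditions: TBSCl, imidazole, DMF, rt
Reagents that add atoms: tert-butyldimethylsilyl chloride, CC(C)(C)[Si](C)(C)Cl
Why: Silylation of the secondary alcohol. A silyl ether is chosen because, unlike an ester, it cannot capture the C14 cation of step 16 through a five- or six-membered ring.

Step 15
Reactants: 20 tert-butyldimethyl[(8-methyl-4-methylidenenon-7-en-2-yl)oxy]silane
Product: 21 tert-butyl({6-[(2S)-3,3-dimethyloxiran-2-yl]-4-methylidenehexan-2-yl}oxy)dimethylsilane
Conditions: ent-Shi ketone (L-fructose-derived, 30 mol %), Oxone (2KHSO5·KHSO4·K2SO4), K2CO3, Bu4NHSO4, MeCN/CH2(OMe)2/aq. Na2B4O7, 0 °C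
Reagents that add atoms: potassium peroxymonosulfate, [K+].[O-]S(=O)(=O)OO
Why: Shi dioxirane epoxidation. The electron-rich trisubstituted alkene reacts before the 1,1-disubstituted one, and the spiro transition state of the L-fructose-derived ketone should deliver the S epoxide (future C17).

Step 16
Reactants: 21 tert-butyl({6-[(2S)-3,3-dimethyloxiran-2-yl]-4-methylidenehexan-2-yl}oxy)dimethylsilane
Product: 22 tert-butyl({1-[(1R,4S)-3,3-dimethyl-7-oxabicyclo[2.2.1]heptan-1-yl]propan-2-yl}oxy)dimethylsilane
Conditions: BF3·OEt2 (0.5 equiv), CH2Cl2, −78 → −40 °C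
Reagents that add atoms: none
Why: Lewis-acid epoxy-olefin cyclisation ending in oxygen capture, as known for 2,6-dimethylhepta-1,5-diene monoepoxide. The epoxide opens at C18, the methylidene carbon C21 attacks, and the C17 oxygen traps the tertiary C14 cation. C17 is untouched and the bridge can only close cis, so C14 follows from C17.

Step 17
Reactants: 22 tert-butyl({1-[(1R,4S)-3,3-dimethyl-7-oxabicyclo[2.2.1]heptan-1-yl]propan-2-yl}oxy)dimethylsilane
Product: 23 1-[(1R,4S)-3,3-dimethyl-7-oxabicyclo[2.2.1]heptan-1-yl]propan-2-ol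
Conditions: TBAF, THF, rt
Reagents that add atoms: none
Why: Fluoride cleavage of a secondary silyl ether; the bicyclic ether is inert to fluoride.

Step 18
Reactants: 23 1-[(1R,4S)-3,3-dimethyl-7-oxabicyclo[2.2.1]heptan-1-yl]propan-2-ol
Product: 24 1-[(1R,4S)-3,3-dimethyl-7-oxabicyclo[2.2.1]heptan-1-yl]propan-2-one
Conditions: Dess–Martin periodinane, NaHCO3, CH2Cl2, rt
Reagents that add atoms: none
Why: Neutral oxidation of the secondary alcohol; buffered conditions avoid enolisation toward C13 and opening of the bridge.

Step 19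
Reactants: 16 methyl (3R)-3-[(1S,2R)-3-(2-{[tert-butyl(dimethyl)silyl]oxy}ethyl)-2-formyl-1,2-dimethylcyclopent-3-en-1-yl]butanoate; 24 1-[(1R,4S)-3,3-dimethyl-7-oxabicyclo[2.2.1]heptan-1-yl]propan-2-one
Product: 25 methyl (3R)-3-[(1S,2R)-3-(2-{[tert-butyl(dimethyl)silyl]oxy}ethyl)-2-{(1R)-4-[(1R,4S)-3,3-dimethyl-7-oxabicyclo[2.2.1]heptan-1-yl]-1-hydroxy-3-oxobutyl}-1,2-dimethylcyclopent-3-en-1-yl]butanoate
Conditions: 24, (−)-Ipc2BCl, Et3N, Et2O, −78 → 0 °C; 16, −78 → −20 °C; MeOH, pH 7 buffer, H2O2, 0 °C
Reagents that add atoms: none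
Why: Paterson boron aldol, in which the bulky chloroborane enolises only the methyl side of 24 and aldehyde 16 has no α-hydrogen. C23 is set by the reagent, the (−)-antipode being chosen for attack on the Re face of the aldehyde (O > C24 > H), which gives 23R, on the basis that the (−)-reagent is associated with Re-face attack for methyl ketone enolates. The adduct from any minor enantiomer of 24 is a diastereomer and should be removable here.

Step 20
Reactants: 25 methyl (3R)-3-[(1S,2R)-3-(2-{[tert-butyl(dimethyl)silyl]oxy}ethyl)-2-{(1R)-4-[(1R,4S)-3,3-dimethyl-7-oxabicyclo[2.2.1]heptan-1-yl]-1-hydroxy-3-oxobutyl}-1,2-dimethylcyclopent-3-en-1-yl]butanoate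
Product: 26 methyl (3R)-3-[(1S,2R)-3-(2-{[tert-butyl(dimethyl)silyl]oxy}ethyl)-2-{(1R)-1-{[tert-butyl(dimethyl)silyl]oxy}-4-[(1R,4S)-3,3-dimethyl-7-oxabicyclo[2.2.1]heptan-1-yl]-3-oxobutyl}-1,2-dimethylcyclopent-3-en-1-yl]butanoate
Conditions: TBSOTf, 2,6-lutidine, CH2Cl2, −78 → 0 °C
Reagents that add atoms: tert-butyldimethylsilyl triflate, CC(C)(C)[Si](C)(C)OS(=O)(=O)C(F)(F)F
Why: Silylation of a hindered secondary alcohol with the triflate and a weak base, which leaves the β-hydroxy ketone intact. The ether blocks lactol formation with C11 and retro-aldol in the following steps.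

Step 21
Reactants: 26 methyl (3R)-3-[(1S,2R)-3-(2-{[tert-butyl(dimethyl)silyl]oxy}ethyl)-2-{(1R)-1-{[tert-butyl(dimethyl)silyl]oxy}-4-[(1R,4S)-3,3-dimethyl-7-oxabicyclo[2.2.1]heptan-1-yl]-3-oxobutyl}-1,2-dimethylcyclopent-3-en-1-yl]butanoate
Product: 27 methyl (3R)-3-[(1S,2R)-2-{(1R)-1-{[tert-butyl(dimethyl)silyl]oxy}-4-[(1R,4S)-3,3-dimethyl-7-oxabicyclo[2.2.1]heptan-1-yl]-3-oxobutyl}-3-(2-hydroxyethyl)-1,2-dimethylcyclopent-3-en-1-yl]butanoate
Conditions: HF·pyridine, pyridine, THF, 0 °C → rt
Reagents that add atoms: none
Why: Buffered HF·pyridine removes a primary silyl ether much faster than a secondary one, and the C23 ether is neopentylic as well.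

Step 22
Reactants: 27 methyl (3R)-3-[(1S,2R)-2-{(1R)-1-{[tert-butyl(dimethyl)silyl]oxy}-4-[(1R,4S)-3,3-dimethyl-7-oxabicyclo[2.2.1]heptan-1-yl]-3-oxobutyl}-3-(2-hydroxyethyl)-1,2-dimethylcyclopent-3-en-1-yl]butanoate
Product: 28 methyl (3R)-3-[(1S,2R)-2-{(1R)-1-{[tert-butyl(dimethyl)silyl]oxy}-4-[(1R,4S)-3,3-dimethyl-7-oxabicyclo[2.2.1]heptan-1-yl]-3-oxobutyl}-1,2-dimethyl-3-(2-oxoethyl)cyclopent-3-en-1-yl]butanoate
Conditions: Dess–Martin periodinane, NaHCO3, CH2Cl2, 0 °C
Reagents that add atoms: none
Why: Buffered neutral oxidation to the β,γ-unsaturated aldehyde, which is used crude so that C8=C9 does not move into conjugation.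

Step 23
Reactants: 28 methyl (3R)-3-[(1S,2R)-2-{(1R)-1-{[tert-butyl(dimethyl)silyl]oxy}-4-[(1R,4S)-3,3-dimethyl-7-oxabicyclo[2.2.1]heptan-1-yl]-3-oxobutyl}-1,2-dimethyl-3-(2-oxoethyl)cyclopent-3-en-1-yl]butanoate
Product: 29 methyl (3R)-3-[(1S,7R,7aS)-7-{[tert-butyl(dimethyl)silyl]oxy}-5-{[(1S,4S)-3,3-dimethyl-7-oxabicyclo[2.2.1]heptan-1-yl]methyl}-4-formyl-1,7a-dimethyl-2,6,7,7a-tetrahydro-1H-inden-1-yl]butanoate
Conditions: Bn2NH·CF3CO2H (0.3 equiv), PhMe, rt → 50 °C
Reagents that add atoms: none
Why: Amine-salt intramolecular aldol condensation. The secondary amine forms the enamine of the aldehyde far faster than that of the hindered ketone, C10 adds to C12 in a six-membered closure, and loss of water gives the conjugated dienal. No stereocentre is formed.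

Step 24
Reactants: 29 methyl (3R)-3-[(1S,7R,7aS)-7-{[tert-butyl(dimethyl)silyl]oxy}-5-{[(1S,4S)-3,3-dimethyl-7-oxabicyclo[2.2.1]heptan-1-yl]methyl}-4-formyl-1,7a-dimethyl-2,6,7,7a-tetrahydro-1H-inden-1-yl]butanoate
Product: 30 (1S,7R,7aS)-7-{[tert-butyl(dimethyl)silyl]oxy}-5-{[(1S,4S)-3,3-dimethyl-7-oxabicyclo[2.2.1]heptan-1-yl]methyl}-1-[(2R)-4-methoxy-4-oxobutan-2-yl]-1,7a-dimethyl-2,6,7,7a-tetrahydro-1H-indene-4-carboxylic acid
Conditions: NaClO2, NaH2PO4, 2-methylbut-2-ene, t-BuOH/H2O, rt
Reagents that add atoms: sodium chlorite, [Na+].[O-]Cl=O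
Why: Pinnick oxidation, which converts hindered unsaturated aldehydes to acids without touching the alkenes; the alkene scavenger removes hypochlorite.

Step 25
Reactants: 30 (1S,7R,7aS)-7-{[tert-butyl(dimethyl)silyl]oxy}-5-{[(1S,4S)-3,3-dimethyl-7-oxabicyclo[2.2.1]heptan-1-yl]methyl}-1-[(2R)-4-methoxy-4-oxobutan-2-yl]-1,7a-dimethyl-2,6,7,7a-tetrahydro-1H-indene-4-carboxylic acid
Product: 31 (1S,7R,7aS)-5-{[(1S,4S)-3,3-dimethyl-7-oxabicyclo[2.2.1]heptan-1-yl]methyl}-7-hydroxy-1-[(2R)-4-methoxy-4-oxobutan-2-yl]-1,7a-dimethyl-2,6,7,7a-tetrahydro-1H-indene-4-carboxylic acid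
Conditions: 48% aq. HF, MeCN, rt
Reagents that add atoms: none
Why: Acidic fluoride removes the hindered secondary silyl ether. C23 is homoallylic, not allylic, so ionisation is not expected, and lactonisation onto C11 is excluded because it would put the C10=C12 alkene at a bridgehead.

Step 26
Reactants: 31 (1S,7R,7aS)-5-{[(1S,4S)-3,3-dimethyl-7-oxabicyclo[2.2.1]heptan-1-yl]methyl}-7-hydroxy-1-[(2R)-4-methoxy-4-oxobutan-2-yl]-1,7a-dimethyl-2,6,7,7a-tetrahydro-1H-indene-4-carboxylic acid
Product: 32 (1S,7R,7aS)-1-[(2R)-1-carboxypropan-2-yl]-5-{[(1S,4S)-3,3-dimethyl-7-oxabicyclo[2.2.1]heptan-1-yl]methyl}-7-hydroxy-1,7a-dimethyl-2,6,7,7a-tetrahydro-1H-indene-4-carboxylic acid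
Conditions: LiOH, THF/MeOH/H2O, rt; then 1 M HCl to pH 3
Reagents that add atoms: lithium hydroxide, [Li+].[OH-]
Why: Saponification of the unhindered methyl ester. C2 is β to the ester and cannot epimerise, and the conjugated C11 carboxylate is inert.

## Compound list

1 | but-3-yn-1-ol | C#CCCO | starting material
2 | tert-butyl(but-3-yn-1-yloxy)dimethylsilane | C#CCCO[Si](C)(C)C(C)(C)C | intermediate
3 | 5-{[tert-butyl(dimethyl)silyl]oxy}pent-2-yn-1-ol | OCC#CCCO[Si](C)(C)C(C)(C)C | intermediate
4 | [(5-bromopent-3-yn-1-yl)oxy](tert-butyl)dimethylsilane | BrCC#CCCO[Si](C)(C)C(C)(C)C | intermediate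
5 | (3R)-5-methoxy-3-methyl-5-oxopentanoic acid | C[C@H](CC(=O)O)CC(=O)OC | starting material
6 | methyl (3R)-5-hydroxy-3-methylpentanoate (not isolated) | C[C@H](CCO)CC(=O)OC | intermediate
7 | (4R)-4-methyloxan-2-one | C[C@@H]1CCOC(=O)C1 | intermediate
8 | (3S,4R)-3,4-dimethyloxan-2-one (trans) | C[C@@H]1CCOC(=O)[C@H]1C | intermediate
9 | (3S,4R)-3-(5-{[tert-butyl(dimethyl)silyl]oxy}pent-2-yn-1-yl)-3,4-dimethyloxan-2-one | C[C@@H]1CCOC(=O)[C@@]1(C)CC#CCCO[Si](C)(C)C(C)(C)C | intermediate
10 | (3S)-8-{[tert-butyl(dimethyl)silyl]oxy}-3-[(2R)-4-hydroxybutan-2-yl]-3-methyloct-5-yn-2-one (open form of the lactol) | C[C@H](CCO)[C@](C)(CC#CCCO[Si](C)(C)C(C)(C)C)C(C)=O | intermediate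
11 | (3R,4S)-4-acetyl-9-{[tert-butyl(dimethyl)silyl]oxy}-3,4-dimethylnon-6-ynoic acid | C[C@H](CC(=O)O)[C@](C)(CC#CCCO[Si](C)(C)C(C)(C)C)C(C)=O | intermediate
12 | methyl (3R,4S)-4-acetyl-9-{[tert-butyl(dimethyl)silyl]oxy}-3,4-dimethylnon-6-ynoate | C[C@H](CC(=O)OC)[C@](C)(CC#CCCO[Si](C)(C)C(C)(C)C)C(C)=O | intermediate
13 | methyl (3R,4S)-9-{[tert-butyl(dimethyl)silyl]oxy}-4-(1-methoxyprop-1-en-2-yl)-3,4-dimethylnon-6-ynoate (E/Z mixture, not isolated) | C[C@H](CC(=O)OC)[C@](C)(CC#CCCO[Si](C)(C)C(C)(C)C)C(C)=COC | intermediate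
14 | methyl (3R,4S)-9-{[tert-butyl(dimethyl)silyl]oxy}-3,4-dimethyl-4-(1-oxopropan-2-yl)non-6-ynoate (both epimers at the formyl-bearing carbon) | C[C@H](CC(=O)OC)[C@](C)(CC#CCCO[Si](C)(C)C(C)(C)C)C(C)C=O | intermediate
15 | methyl (3R,4S)-9-{[tert-butyl(dimethyl)silyl]oxy}-4-[(1E)-1-{[tert-butyl(dimethyl)silyl]oxy}prop-1-en-2-yl]-3,4-dimethylnon-6-ynoate | C[C@H](CC(=O)OC)[C@](C)(CC#CCCO[Si](C)(C)C(C)(C)C)/C(C)=C/O[Si](C)(C)C(C)(C)C | intermediate
16 | methyl (3R)-3-[(1S,2R)-3-(2-{[tert-butyl(dimethyl)silyl]oxy}ethyl)-2-formyl-1,2-dimethylcyclopent-3-en-1-yl]butanoate (formyl cis to the ring methyl on the neighbouring carbon) | C[C@H](CC(=O)OC)[C@]1(C)CC=C(CCO[Si](C)(C)C(C)(C)C)[C@@]1(C)C=O | intermediate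
17 | 4-methylpent-4-en-2-ol (racemic) | CC(O)CC(C)=C | starting material
18 | 1-bromo-3-methylbut-2-ene | CC(C)=CCBr | starting material
19 | 8-methyl-4-methylidenenon-7-en-2-ol (racemic) | CC(O)CC(=C)CCC=C(C)C | intermediate
20 | tert-butyldimethyl[(8-methyl-4-methylidenenon-7-en-2-yl)oxy]silane | CC(O[Si](C)(C)C(C)(C)C)CC(=C)CCC=C(C)C | intermediate
21 | tert-butyl({6-[(2S)-3,3-dimethyloxiran-2-yl]-4-methylidenehexan-2-yl}oxy)dimethylsilane (both carbinol epimers) | CC(O[Si](C)(C)C(C)(C)C)CC(=C)CC[C@@H]1OC1(C)C | intermediate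
22 | tert-butyl({1-[(1R,4S)-3,3-dimethyl-7-oxabicyclo[2.2.1]heptan-1-yl]propan-2-yl}oxy)dimethylsilane (both carbinol epimers) | CC(O[Si](C)(C)C(C)(C)C)C[C@]12CC[C@H](O1)C(C)(C)C2 | intermediate
23 | 1-[(1R,4S)-3,3-dimethyl-7-oxabicyclo[2.2.1]heptan-1-yl]propan-2-ol (both carbinol epimers) | CC(O)C[C@]12CC[C@H](O1)C(C)(C)C2 | intermediate
24 | 1-[(1R,4S)-3,3-dimethyl-7-oxabicyclo[2.2.1]heptan-1-yl]propan-2-one | CC(=O)C[C@]12CC[C@H](O1)C(C)(C)C2 | intermediate
25 | methyl (3R)-3-[(1S,2R)-3-(2-{[tert-butyl(dimethyl)silyl]oxy}ethyl)-2-{(1R)-4-[(1R,4S)-3,3-dimethyl-7-oxabicyclo[2.2.1]heptan-1-yl]-1-hydroxy-3-oxobutyl}-1,2-dimethylcyclopent-3-en-1-yl]butanoate | C[C@H](CC(=O)OC)[C@]1(C)CC=C(CCO[Si](C)(C)C(C)(C)C)[C@@]1(C)[C@H](O)CC(=O)C[C@]23CC[C@H](O2)C(C)(C)C3 | intermediate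
26 | methyl (3R)-3-[(1S,2R)-3-(2-{[tert-butyl(dimethyl)silyl]oxy}ethyl)-2-{(1R)-1-{[tert-butyl(dimethyl)silyl]oxy}-4-[(1R,4S)-3,3-dimethyl-7-oxabicyclo[2.2.1]heptan-1-yl]-3-oxobutyl}-1,2-dimethylcyclopent-3-en-1-yl]butanoate | C[C@H](CC(=O)OC)[C@]1(C)CC=C(CCO[Si](C)(C)C(C)(C)C)[C@@]1(C)[C@H](O[Si](C)(C)C(C)(C)C)CC(=O)C[C@]23CC[C@H](O2)C(C)(C)C3 | intermediate
27 | methyl (3R)-3-[(1S,2R)-2-{(1R)-1-{[tert-butyl(dimethyl)silyl]oxy}-4-[(1R,4S)-3,3-dimethyl-7-oxabicyclo[2.2.1]heptan-1-yl]-3-oxobutyl}-3-(2-hydroxyethyl)-1,2-dimethylcyclopent-3-en-1-yl]butanoate | C[C@H](CC(=O)OC)[C@]1(C)CC=C(CCO)[C@@]1(C)[C@H](O[Si](C)(C)C(C)(C)C)CC(=O)C[C@]23CC[C@H](O2)C(C)(C)C3 | intermediate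
28 | methyl (3R)-3-[(1S,2R)-2-{(1R)-1-{[tert-butyl(dimethyl)silyl]oxy}-4-[(1R,4S)-3,3-dimethyl-7-oxabicyclo[2.2.1]heptan-1-yl]-3-oxobutyl}-1,2-dimethyl-3-(2-oxoethyl)cyclopent-3-en-1-yl]butanoate | C[C@H](CC(=O)OC)[C@]1(C)CC=C(CC=O)[C@@]1(C)[C@H](O[Si](C)(C)C(C)(C)C)CC(=O)C[C@]23CC[C@H](O2)C(C)(C)C3 | intermediate
29 | methyl (3R)-3-[(1S,7R,7aS)-7-{[tert-butyl(dimethyl)silyl]oxy}-5-{[(1S,4S)-3,3-dimethyl-7-oxabicyclo[2.2.1]heptan-1-yl]methyl}-4-formyl-1,7a-dimethyl-2,6,7,7a-tetrahydro-1H-inden-1-yl]butanoate | C[C@H](CC(=O)OC)[C@]1(C)CC=C2C(C=O)=C(C[C@]34CC[C@H](O3)C(C)(C)C4)C[C@@H](O[Si](C)(C)C(C)(C)C)[C@]21C | intermediate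
30 | (1S,7R,7aS)-7-{[tert-butyl(dimethyl)silyl]oxy}-5-{[(1S,4S)-3,3-dimethyl-7-oxabicyclo[2.2.1]heptan-1-yl]methyl}-1-[(2R)-4-methoxy-4-oxobutan-2-yl]-1,7a-dimethyl-2,6,7,7a-tetrahydro-1H-indene-4-carboxylic acid | C[C@H](CC(=O)OC)[C@]1(C)CC=C2C(C(=O)O)=C(C[C@]34CC[C@H](O3)C(C)(C)C4)C[C@@H](O[Si](C)(C)C(C)(C)C)[C@]21C | intermediate
31 | (1S,7R,7aS)-5-{[(1S,4S)-3,3-dimethyl-7-oxabicyclo[2.2.1]heptan-1-yl]methyl}-7-hydroxy-1-[(2R)-4-methoxy-4-oxobutan-2-yl]-1,7a-dimethyl-2,6,7,7a-tetrahydro-1H-indene-4-carboxylic acid | C[C@H](CC(=O)OC)[C@]1(C)CC=C2C(C(=O)O)=C(C[C@]34CC[C@H](O3)C(C)(C)C4)C[C@@H](O)[C@]21C | intermediate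
32 | (1S,7R,7aS)-1-[(2R)-1-carboxypropan-2-yl]-5-{[(1S,4S)-3,3-dimethyl-7-oxabicyclo[2.2.1]heptan-1-yl]methyl}-7-hydroxy-1,7a-dimethyl-2,6,7,7a-tetrahydro-1H-indene-4-carboxylic acid | C[C@H](CC(=O)O)[C@]1(C)CC=C2C(C(=O)O)=C(C[C@]34CC[C@H](O3)C(C)(C)C4)C[C@@H](O)[C@]21C | target

## Step count and risks

Total: 26 steps. Longest linear sequence: 18 steps (1 to 32: steps 1–3, 6–12 and 19–26). The branch from half-ester 5 (steps 4–12 and 19–26) counts 17 steps, and the branch from alcohol 17 (steps 13–26) counts 14. Steps 1–3 make bromide 4 and steps 13–18 make ketone 24.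

**Step 12 (key step).** The most likely failure is poor or mismatched facial discrimination at C24, since the substrate offers little bias and the ligand may oppose it. A second is protodesilylation of the enol ether back to aldehyde 14 before the C–C bond forms. Fallback: the silyl enol ether is given up and the nucleophile becomes a chiral secondary enamine. Setting out from aldehyde 14, condensation with (1R)-1-phenylethanamine (molecular sieves, PhMe) gives methyl (3R,4S)-9-{[tert-butyl(dimethyl)silyl]oxy}-3,4-dimethyl-4-(1-{[(1R)-1-phenylethyl]imino}propan-2-yl)non-6-ynoate F1. Its enamine tautomer adds to the alkyne activated by (Ph3P)AuNTf2 in the same 5-endo-dig sense and gives methyl (3R)-3-[(1S,2R)-3-(2-{[tert-butyl(dimethyl)silyl]oxy}ethyl)-1,2-dimethyl-2-({[(1R)-1-phenylethyl]imino}methyl)cyclopent-3-en-1-yl]butanoate F2. The facial bias then comes from the covalently bound amine, as in the alkylation of chiral secondary enamines of α-branched carbonyl compounds, and the antipode of the amine is chosen accordingly. Hydrolysis of F2 with aqueous acetic acid returns the route at 16.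

**Step 10.** The basic ylide may enolise the hindered methyl ketone instead of adding to it, so that 12 is recovered, or may attack the ester on forcing. Fallback: from 12, trimethylsulfonium ylide (Corey–Chaykovsky) should add to the ketone and give methyl (3R,4S)-9-{[tert-butyl(dimethyl)silyl]oxy}-3,4-dimethyl-4-(2-methyloxiran-2-yl)non-6-ynoate F3. A Lewis acid at low temperature then rearranges F3 by 1,2-hydride shift (Meinwald rearrangement) to aldehyde 14, where the route is rejoined.

**Step 16.** Proton loss from the C14 cation, or hydride shift within the opened epoxide, may outrun capture by the C17 oxygen and give cyclohexenols or a ketone in place of the bridge. Fallback: from 21, reductive epoxide opening with Cp2TiCl and radical cyclisation should give (1S)-4-(2-{[tert-butyl(dimethyl)silyl]oxy}propyl)-2,2-dimethylcyclohex-3-en-1-ol F4 (its double-bond isomers serve equally). Intramolecular alkoxymercuration with Hg(OCOCF3)2 and NaBH4 demercuration then closes the C14–O bond at the tertiary carbon and returns to 22.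

**Step 19.** The reagent-controlled facial selectivity at C23 may be eroded or opposed by the bias of the α-quaternary aldehyde, and the adduct may undergo retro-aldol on work-up. Fallback: from 24, kinetic enolisation and silylation give trimethyl({3-[(1R,4S)-3,3-dimethyl-7-oxabicyclo[2.2.1]heptan-1-yl]prop-1-en-2-yl}oxy)silane F5. A BF3·OEt2-mediated Mukaiyama aldol of F5 with 16 proceeds through an open transition state and relies on the diastereofacial preference of the aldehyde itself instead of on the reagent, and returns at 25.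

**Step 23.** Three processes compete with the desired closure: enolisation of the C12 ketone toward C22 with loss of the C23 silyloxy group, migration of C8=C9 into conjugation before closure, and attack through C8 of the dienamine. Fallback: from 28, silylation at −78 °C gives the tert-butyldimethylsilyl dienol ether of the aldehyde F6. A TiCl4-mediated intramolecular Mukaiyama aldol onto the C12 ketone gives the tertiary aldol F7, and dehydration (MsCl, Et3N, then DBU) returns at 29.

## Further compounds

F1 | step 12 | methyl (3R,4S)-9-{[tert-butyl(dimethyl)silyl]oxy}-3,4-dimethyl-4-(1-{[(1R)-1-phenylethyl]imino}propan-2-yl)non-6-ynoate | C[C@H](CC(=O)OC)[C@](C)(CC#CCCO[Si](C)(C)C(C)(C)C)C(C)C=N[C@H](C)c1ccccc1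
F2 | step 12 | methyl (3R)-3-[(1S,2R)-3-(2-{[tert-butyl(dimethyl)silyl]oxy}ethyl)-1,2-dimethyl-2-({[(1R)-1-phenylethyl]imino}methyl)cyclopent-3-en-1-yl]butanoate | C[C@H](CC(=O)OC)[C@]1(C)CC=C(CCO[Si](C)(C)C(C)(C)C)[C@@]1(C)C=N[C@H](C)c1ccccc1
F3 | step 10 | methyl (3R,4S)-9-{[tert-butyl(dimethyl)silyl]oxy}-3,4-dimethyl-4-(2-methyloxiran-2-yl)non-6-ynoate | C[C@H](CC(=O)OC)[C@](C)(CC#CCCO[Si](C)(C)C(C)(C)C)C1(C)CO1
F4 | step 16 | (1S)-4-(2-{[tert-butyl(dimethyl)silyl]oxy}propyl)-2,2-dimethylcyclohex-3-en-1-ol | CC(O[Si](C)(C)C(C)(C)C)CC1=CC(C)(C)[C@@H](O)CC1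
F5 | step 19 | trimethyl({3-[(1R,4S)-3,3-dimethyl-7-oxabicyclo[2.2.1]heptan-1-yl]prop-1-en-2-yl}oxy)silane | C=C(O[Si](C)(C)C)C[C@]12CC[C@H](O1)C(C)(C)C2
F6 | step 23 | tert-butyldimethylsilyl dienol ether of aldehyde 28 (1-silyloxy-1,3-diene over C11, C10, C9, C8) | C[C@H](CC(=O)OC)[C@]1(C)CC=C(C=CO[Si](C)(C)C(C)(C)C)[C@@]1(C)[C@H](O[Si](C)(C)C(C)(C)C)CC(=O)C[C@]23CC[C@H](O2)C(C)(C)C3
F7 | step 23 | tertiary aldol from closure of C10 onto C12 (β-hydroxy aldehyde, epimers at C10 and C12) | C[C@H](CC(=O)OC)[C@]1(C)CC=C2C(C=O)C(O)(C[C@]34CC[C@H](O3)C(C)(C)C4)C[C@@H](O[Si](C)(C)C(C)(C)C)[C@]21C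
A1 | alternative 1 | methyl 3,3-dimethyl-2-oxo-6-(phenylsulfonyl)-7-oxabicyclo[2.2.1]heptane-1-carboxylate | COC(=O)[C@]12[C@H](S(=O)(=O)c3ccccc3)C[C@H](O1)C(C)(C)C2=O
A2 | alternative 1 | methyl 2-diazo-4,4-dimethyl-3,5-dioxopentanoate | COC(=O)C(=[N+]=[N-])C(=O)C(C)(C)C=O
A3 | alternative 1 | phenyl vinyl sulfone | C=CS(=O)(=O)c1ccccc1
A4 | alternative 2 | hydrindan-8-one cycloadduct | C[C@H](CC(=O)OC)[C@]1(C)CC(=O)[C@H]2C(C(=O)OC)=C(C[C@]34CC[C@H](O3)C(C)(C)C4)C[C@@H](O[Si](C)(C)C(C)(C)C)[C@]21C
A5 | alternative 2 | open-chain 4-oxo-dienoate carrying the silyl enol ether | C[C@H](CC(=O)OC)[C@](C)(CC(=O)C=C(C(=O)OC)C(=C)C[C@]12CC[C@H](O1)C(C)(C)C2)C(C)=CO[Si](C)(C)C(C)(C)C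
A6 | alternative 3 | silylated dimethyl ester of the target | C[C@H](CC(=O)OC)[C@]1(C)CC=C2C(C(=O)OC)=C(C[C@]34CC[C@H](O3)C(C)(C)C4)C[C@@H](O[Si](C)(C)C(C)(C)C)[C@]21C
A7 | alternative 3 | epoxy diene precursor of the cascade | C[C@H](CC(=O)OC)[C@]1(C)CC=C2C(C(=O)OC)=C(CC(=C)CC[C@@H]3OC3(C)C)C[C@@H](O[Si](C)(C)C(C)(C)C)[C@]21C
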